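## Structural features

The target 14 is an open-chain bis(bibenzyl) of four benzene rings. Ring A (4-hydroxyphenyl) is tied by a CH2CH2 bridge to ring B, which is 1,3,5-trisubstituted and also carries a methoxy group and an ether oxygen; that oxygen leads to the para-disubstituted ring C, which a second CH2CH2 bridge ties to ring D. Ring D is a tetrasubstituted benzoic acid with the carboxyl at C1, a free hydroxyl at C2, a methoxy group at C4 and the bridge at C6, so the carboxyl is flanked on both sides. There is no stereocentre and no stereogenic double bond; 14 is achiral and nothing has to be set or preserved stereochemically. The fragile part is the electron-rich, doubly ortho-substituted salicylic acid of ring D, which loses CO2 on heating or in strong acid, and the two free phenols are sensitive to oxidants. The diaryl ether and the saturated bridges are robust. The real difficulty is regiochemical and lies in ring D: the bridge must enter at the one carbon next to the carboxyl while O2 (free) and O4 (methylated) stay differentiated, and the acid must survive to the end. The key step exploits the fact that the C1 carboxyl has exactly one unsubstituted ortho carbon, C6–H, because C2 carries oxygen, so a carboxylate-directed metalation can only reach C6. In the resulting lactone, isocoumarin C8, C6 and C4a correspond to C2, C4 and C6 of the acid, and the lactone O–C3 bond is benzylic to ring C, so hydrogen can cut it again.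

## Logic of the disconnections

**14 to 12.** Going backwards, the carboxyl oxygen is joined to the bridge carbon next to ring C, a C3=C4 double bond is introduced and both phenols are benzylated. The carboxyl is then held as a neutral lactone that cannot decarboxylate, and hydrogen alone undoes all four changes. The gain is that the sensitive hydroxy acid appears only in a last, mild step. The demand is that one hydrogenation saturates the enol-lactone alkene, cleaves two aryl benzyl ethers and cleaves the benzylic lactone C–O bond (through 13), while the diaryl ether and the arenes stay intact.

**12 to 3 and 10.** Two bonds are cut: the C–C bond between C6 of ring D and the first bridge carbon, and the lactone O–C3 bond. This separates ring D, with all its oxygen functions already correctly placed, from the whole A–B–C assembly. The cut is made there because the carboxyl can direct a metal to its only free ortho C–H and then close the ring on the new alkene. The forward step must palladate C6–H and not lose CO2, must arylate the terminal alkene carbon (giving 11 in passing), and must tolerate two benzyl ethers and a diaryl ether.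

**3 to 1.** The benzyl–oxygen bond at O2 is cut. The phenol must be masked during the oxidative coupling, and a benzyl group leaves in the final hydrogenation at no extra cost. The forward sequence alkylates both the phenol and the acid (2) and then frees only the acid.

**10 to 9.** The vinyl C=C bond is cut to an aldehyde plus a one-carbon ylide. The aldehyde is the group that made the preceding ether formation possible, so no functional group is wasted. The demand is a clean methylenation of a non-enolisable aryl aldehyde.

**9 to 7 and 8.** The diaryl ether C–O bond on the ring C side is cut. The para-formyl group of 8 activates fluoride displacement, so no copper or palladium is needed. The ether is made after the borane chemistry on purpose, so that the aldehyde never meets a boron hydride or an alkylborane.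

**7 to 4 and 5.** The bond between ring B and its bridge carbon is cut. The purchased ring 5 already has the 1,3,5-pattern with three different substituents, and 4 supplies ring A with its phenol masked and both bridge carbons. The forward step needs anti-Markovnikov hydroboration (6) and a B-alkyl cross-coupling that tolerates a free phenol.

## Other disconnections considered

**Alternative 1:** The cut runs through ring D itself, at the aromatic C1–C6 bond, which unfolds ring D into a linear 3,5,7-trioxo ester.
- Forward key step: the diketo-dioxinone A2 would be heated with a benzylic alcohol. Fragmentation releases an acylketene, which is captured as the benzyl triketo ester. Carbonate base and then acid bring about the C2-to-C7 aldol condensation and dehydration that aromatise the chain to the resorcylate A1.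
- In its favour: carboxyl, both oxygens and the side chain all come from the chain, so the substitution pattern of ring D is not a selectivity question. Ring formation is mild. The benzyl ester falls off by hydrogenolysis together with the benzyl ether.
- Against it here: A1 has free hydroxyls at both C2 and C4, so a selective methylation of O4 is needed. This is feasible because the C2 hydroxyl is hydrogen-bonded to the ester, but it is an extra step. A2 needs a 3-arylpropanoyl unit carrying rings A to C, reachable from 9 only by chain extension, followed by a C-acylation. The polycarbonyl chain can also close through oxygen to a pyranone.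
- Comparison: in structure it builds a six-carbon ring that the chosen plan buys intact. In mechanism it is the better of the two, being ionic and free of the CO2-loss risk of a palladated electron-rich acid. Its endgame is also better, with no lactone C–O bond to hydrogenolyse. In step economy it is clearly worse, at about eleven steps against six.

**Alternative 2:** The cut opens two bonds of ring B.
- Forward key step: dimethyl malonate A5 adds in a Michael reaction to the enone A4, and the methyl ketone then closes onto a malonate ester by Claisen condensation. Hydrolysis and decarboxylation give the dione A3. Oxidative aromatisation with mono-O-methylation would then give 7.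
- In its favour: cheap bulk reagents, no palladium, no bromophenol, robust anionic chemistry. On cost and scalability of 7 it is the equal or the better of the chosen coupling.
- Against it here: it constructs a benzene ring that can be bought with the correct pattern. A4 must first be made from a 3-arylpropanal. Desymmetrising the resorcinol stage to the monomethyl ether needs control.
- Comparison: in structure it addresses only ring B and leaves the real problem, the attachment at ring D, untouched. It is therefore a possible supplier of 7 for the chosen key step, not a rival to it. In mechanism it is equally free of stereochemical issues. In step economy it needs about five steps to 7 where the chosen route needs one.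

**Alternative 3:** The cut opens the C1–C2 and C5–C6 bonds of ring D.
- Forward key step: the ynoate A7 and the silyl ketene acetal diene A8 undergo a Diels–Alder reaction. Loss of the methoxy and silyl groups at the former acetal carbon aromatises the adduct to A6.
- In its favour: A6 arrives with the C2 hydroxyl free, O4 methylated and the carboxyl as a benzyl ester. The polarisation of both partners fixes the regiochemistry. The endgame is a plain hydrogenolysis. On the endgame it is better than the chosen plan. On differentiation of the two oxygens it is its equal, since the chosen plan buys that differentiation.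
- Against it here: a 3-alkylpropiolate is a sluggish dienophile that needs heat, under which the moisture-sensitive diene A8 degrades. A8 must be made fresh. A7 needs a four-carbon alkynoate chain on ring C, about four steps from 9.
- Comparison: in structure it forms two C–C bonds and a ring where one C–C bond onto a purchased ring suffices. In mechanism it is pericyclic and metal-free, avoiding the site-selectivity and decarboxylation questions, but it depends on a fragile diene. In step economy it is worse, at about ten steps.

Key step: step 5

Assumption: compounds 1, 4, 5 and 8 are taken as purchasable. In step 6 the cleavage of the lactone C–O bond is taken to be the slowest of the reductive events.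

## Route

Step 1
Reactants: 1 2-hydroxy-4-methoxybenzoic acid
Product: 3 2-(benzyloxy)-4-methoxybenzoic acid, via benzyl ester 2 (not isolated)
Conditions: BnBr (2.4 equiv), K2CO3 (3 equiv), DMF, 60 °C; then aq KOH, EtOH, 70 °C; HCl to pH 2
Reagents that add atoms: benzyl bromide, BrCc1ccccc1
Why: Williamson O-alkylation of carboxylate and phenoxide gives 2, and saponification in the same flask cleaves only the ester because the aryl benzyl ether is inert to hydroxide; acid–base extraction removes benzyl alcohol.

Step 2
Reactants: 4 1-(benzyloxy)-4-vinylbenzene; 5 3-bromo-5-methoxyphenol
Product: 7 3-{2-[4-(benzyloxy)phenyl]ethyl}-5-methoxyphenol, via B-alkyl-9-BBN borane 6 (not isolated)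
Conditions: 4 (1.3 equiv), 9-BBN (1.25 equiv), THF, 0 °C to rt; then 5 (1.0 equiv), PdCl2(dppf) (5 mol%), aq K3PO4 (4 equiv), THF–DMF, 65 °C
Reagents that add atoms: none
Why: Anti-Markovnikov hydroboration puts boron on the terminal carbon of 4, and the B-alkyl Suzuki–Miyaura coupling transfers the primary alkyl group to the aryl bromide, the bidentate dppf ligand suppressing β-hydride elimination. Keeping 4 in slight excess over 9-BBN leaves no B–H for the phenol, which reacts as its phenoxide and needs no protection.

Step 3
Reactants: 7 3-{2-[4-(benzyloxy)phenyl]ethyl}-5-methoxyphenol; 8 4-fluorobenzaldehyde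
Product: 9 4-(3-{2-[4-(benzyloxy)phenyl]ethyl}-5-methoxyphenoxy)benzaldehyde
Conditions: K2CO3 (2 equiv), DMF, 110 °C
Reagents that add atoms: none
Why: Nucleophilic aromatic substitution by addition–elimination; the para-formyl group stabilises the Meisenheimer intermediate and fluoride is the best leaving group for this mechanism, so the phenoxide of 7 forms the diaryl ether while the benzyl ether and bridge are inert.

Step 4
Reactants: 9 4-(3-{2-[4-(benzyloxy)phenyl]ethyl}-5-methoxyphenoxy)benzaldehyde
Product: 10 1-{2-[4-(benzyloxy)phenyl]ethyl}-3-methoxy-5-(4-vinylphenoxy)benzene
Conditions: Ph3PCH3Br (1.3 equiv), KOtBu (1.25 equiv), THF, 0 °C to rt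
Reagents that add atoms: methyltriphenylphosphonium bromide, C[P+](c1ccccc1)(c1ccccc1)c1ccccc1.[Br-]
Why: Wittig methylenation with the non-stabilised ylide converts the non-enolisable aryl aldehyde into the terminal styrene; no other electrophile is present, and 10 is stored cold with a radical inhibitor.

Step 5
Reactants: 3 2-(benzyloxy)-4-methoxybenzoic acid; 10 1-{2-[4-(benzyloxy)phenyl]ethyl}-3-methoxy-5-(4-vinylphenoxy)benzene
Product: 12 8-(benzyloxy)-3-[4-(3-{2-[4-(benzyloxy)phenyl]ethyl}-5-methoxyphenoxy)phenyl]-6-methoxy-1H-isochromen-1-one, via (E)-stilbene acid 11 (not isolated)
Conditions: 3 (1.5 equiv), 10 (1.0 equiv), Pd(OAc)2 (10 mol%), Cu(OAc)2 (20 mol%), air, 4 Å MS, DMF, 100 °C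
Reagents that add atoms: none
Why: The carboxylate of 3 binds divalent palladium and delivers it to C6–H, the only ortho C–H because C2 carries the benzyloxy group, by acetate-assisted concerted metalation–deprotonation to give a five-membered palladacycle. Styrene 10 inserts with the aryl group going to the terminal carbon and palladium to the benzylic carbon, and syn β-hydride elimination releases the (E)-stilbene acid 11. Divalent palladium then coordinates the alkene of 11 and the carboxylate attacks anti at the carbon bearing ring C, a 6-endo-trig oxypalladation favoured because the para-aryloxy group of ring C stabilises positive character there; palladium ends at C4 cis to H-3, so a second syn β-hydride elimination forms the C3=C4 bond of 12. Zerovalent palladium is returned to the divalent state by Cu(OAc)2, which air reoxidises, so water is the only by-product. The closest known reaction type is the palladium-catalysed oxidative coupling of benzoic acids with vinylarenes to 3-arylisocoumarins, a carboxylate-directed Fujiwara–Moritani olefination followed by Wacker-type lactonisation. No stereocentre is formed, and the only stereo-element, the E alkene of 11, is consumed in the ring closure. The selectivities needed are the site of C–H activation (secured by the carboxylate director and the single open ortho position), C–H palladation over ipso-palladation with loss of CO2 (favoured by acetate ligands, the absence of silver salts and a temperature held at 100 °C) and terminal arylation of the alkene (secured by the preference for benzylic palladium). The 6-endo versus 5-exo choice is not critical, since the isomeric benzylidenephthalide or unclosed 11 would be reduced to the same acid 14 in step 6.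

Step 6
Reactants: 12 8-(benzyloxy)-3-[4-(3-{2-[4-(benzyloxy)phenyl]ethyl}-5-methoxyphenoxy)phenyl]-6-methoxy-1H-isochromen-1-one
Product: 14 2-hydroxy-6-{2-[4-(3-[2-(4-hydroxyphenyl)ethyl]-5-methoxyphenoxy)phenyl]ethyl}-4-methoxybenzoic acid, via debenzylated dihydroisocoumarin 13 (not isolated)
Conditions: H2 (3 atm), 10% Pd/C, EtOAc–AcOH (10:1), rt to 40 °C
Reagents that add atoms: none
Why: Heterogeneous hydrogenation saturates the C3=C4 enol-lactone alkene and removes both O-benzyl groups to give racemic 13, whose C3–O bond is a benzylic carboxylate activated by the para-aryloxy ring C and undergoes hydrogenolysis to free the acid and the saturated bridge. The C3 stereocentre of 13 is destroyed in that cleavage, so its configuration does not matter; weak acid and near-ambient temperature avoid decarboxylation of 14.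

## Compound list

1 | 2-hydroxy-4-methoxybenzoic acid | COc1ccc(C(=O)O)c(O)c1 | starting material
2 | benzyl 2-(benzyloxy)-4-methoxybenzoate | COc1ccc(C(=O)OCc2ccccc2)c(OCc2ccccc2)c1 | intermediate (not isolated)
3 | 2-(benzyloxy)-4-methoxybenzoic acid | COc1ccc(C(=O)O)c(OCc2ccccc2)c1 | intermediate
4 | 1-(benzyloxy)-4-vinylbenzene | C=Cc1ccc(OCc2ccccc2)cc1 | starting material
5 | 3-bromo-5-methoxyphenol | COc1cc(O)cc(Br)c1 | starting material
6 | 9-{2-[4-(benzyloxy)phenyl]ethyl}-9-borabicyclo[3.3.1]nonane | C(CB1C2CCCC1CCC2)c1ccc(OCc2ccccc2)cc1 | intermediate (not isolated)
7 | 3-{2-[4-(benzyloxy)phenyl]ethyl}-5-methoxyphenol | COc1cc(O)cc(CCc2ccc(OCc3ccccc3)cc2)c1 | intermediate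
8 | 4-fluorobenzaldehyde | O=Cc1ccc(F)cc1 | starting material
9 | 4-(3-{2-[4-(benzyloxy)phenyl]ethyl}-5-methoxyphenoxy)benzaldehyde | COc1cc(CCc2ccc(OCc3ccccc3)cc2)cc(Oc2ccc(C=O)cc2)c1 | intermediate
10 | 1-{2-[4-(benzyloxy)phenyl]ethyl}-3-methoxy-5-(4-vinylphenoxy)benzene | C=Cc1ccc(Oc2cc(OC)cc(CCc3ccc(OCc4ccccc4)cc3)c2)cc1 | intermediate
11 | (E)-2-(benzyloxy)-6-{2-[4-(3-{2-[4-(benzyloxy)phenyl]ethyl}-5-methoxyphenoxy)phenyl]ethenyl}-4-methoxybenzoic acid | COc1cc(OCc2ccccc2)c(C(=O)O)c(/C=C/c2ccc(Oc3cc(OC)cc(CCc4ccc(OCc5ccccc5)cc4)c3)cc2)c1 | intermediate (not isolated)
12 | 8-(benzyloxy)-3-[4-(3-{2-[4-(benzyloxy)phenyl]ethyl}-5-methoxyphenoxy)phenyl]-6-methoxy-1H-isochromen-1-one | COc1cc(OCc2ccccc2)c2c(c1)C=C(c1ccc(Oc3cc(OC)cc(CCc4ccc(OCc5ccccc5)cc4)c3)cc1)OC2=O | intermediate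
13 | rac-8-hydroxy-3-[4-(3-[2-(4-hydroxyphenyl)ethyl]-5-methoxyphenoxy)phenyl]-6-methoxy-3,4-dihydro-1H-isochromen-1-one (racemic at C3) | COc1cc(O)c2c(c1)CC(c1ccc(Oc3cc(OC)cc(CCc4ccc(O)cc4)c3)cc1)OC2=O | intermediate (not isolated)
14 | 2-hydroxy-6-{2-[4-(3-[2-(4-hydroxyphenyl)ethyl]-5-methoxyphenoxy)phenyl]ethyl}-4-methoxybenzoic acid | COc1cc(CCc2ccc(O)cc2)cc(Oc2ccc(CCc3cc(OC)cc(O)c3C(=O)O)cc2)c1 | target

## Step count and least certain steps

Total step count: 6 (step 1 and step 2 are each two-stage, one-flask operations).
Longest linear sequence: 5 steps (steps 2, 3, 4, 5 and 6, from 4 and 5).

**Step 5 (key step).** The most likely failure is ipso-palladation at C1 with loss of CO2 in place of ortho C–H palladation. Acid 3 is electron-rich and its carboxyl is twisted out of plane by the ortho benzyloxy group, which is the situation that favours decarboxylative metalation; the doubly ortho-substituted 11 is even more prone to it until the lactone closes. Oxidative dimerisation or polymerisation of the styrene at 100 °C is the second concern.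

The fallback avoids C–H activation altogether and uses toluate-anion chemistry. It sets out from aldehyde 9. Commercial methyl 2-hydroxy-4-methoxy-6-methylbenzoate F1 would be benzylated (BnBr, K2CO3, DMF) to methyl 2-(benzyloxy)-4-methoxy-6-methylbenzoate F2. Lateral lithiation of F2 with LiN(iPr)2 in THF at −78 °C and addition of 9 would give a benzylic alkoxide that closes onto the neighbouring ester. The product would be racemic 8-(benzyloxy)-3-[4-(3-{2-[4-(benzyloxy)phenyl]ethyl}-5-methoxyphenoxy)phenyl]-6-methoxy-3,4-dihydro-1H-isochromen-1-one F3. Under the conditions of step 6, F3 loses both benzyl groups and so comes back to the route at 13, which goes on to 14. Steps 4 and 5 and acid 3 are then not needed.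

**Step 6.** The most likely failure is stalling at the lactone after fast alkene saturation and debenzylation. A secondary benzylic carboxylate is cleaved more slowly than an aryl benzyl ether, and forcing it with heat or strong acid invites loss of CO2 from 14.

The fallback removes the C–O cleavage from the plan by never closing the lactone. It sets out from 3 and 10. With [Cp*RhCl2]2 (trivalent rhodium, 2 mol%) and Cu(OAc)2 (2 equiv) in DMF at 100 °C, the carboxylate-directed olefination should stop at the open acid 11, because the styryl alkene is not a Michael acceptor. 11 is then isolated. Hydrogenation of 11 (H2, Pd/C, EtOAc, rt) reduces only an alkene and two benzyl ethers and comes back to the route at 14.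

**Step 2.** The most likely failure is slow oxidative addition into the bromide of the electron-rich phenoxide form of 5, so that protodeboronation and β-hydride elimination of the alkyl group compete.

The fallback replaces the alkylborane by an alkene coupling followed by a chemoselective reduction. It sets out from 4 and 5. A Mizoroki–Heck reaction (Pd(OAc)2, P(o-tol)3, Et3N, DMF, 100 °C) would give (E)-3-{2-[4-(benzyloxy)phenyl]ethenyl}-5-methoxyphenol F4. Diimide, generated from p-toluenesulfonyl hydrazide and NaOAc in refluxing aqueous THF, would saturate the alkene without touching the benzyl ether. This comes back to the route at 7.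

**Step 3.** The most likely failure is base-induced disproportionation or air oxidation of the aldehyde during prolonged heating with carbonate, competing with a substitution that is only moderately fast for this phenoxide.

The fallback forms the diaryl ether by copper-mediated oxidative coupling at room temperature. It sets out from 7. Chan–Lam coupling with (4-vinylphenyl)boronic acid F5 (Cu(OAc)2, pyridine, air, 4 Å MS, CH2Cl2, rt) would install the vinylphenyl group directly. This comes back to the route at 10 and also bypasses step 4.

## Further compounds

F1 | step 5 | methyl 2-hydroxy-4-methoxy-6-methylbenzoate | COC(=O)c1c(C)cc(OC)cc1O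
F2 | step 5 | methyl 2-(benzyloxy)-4-methoxy-6-methylbenzoate | COC(=O)c1c(C)cc(OC)cc1OCc1ccccc1
F3 | step 5 | rac-8-(benzyloxy)-3-[4-(3-{2-[4-(benzyloxy)phenyl]ethyl}-5-methoxyphenoxy)phenyl]-6-methoxy-3,4-dihydro-1H-isochromen-1-one | COc1cc(OCc2ccccc2)c2c(c1)CC(c1ccc(Oc3cc(OC)cc(CCc4ccc(OCc5ccccc5)cc4)c3)cc1)OC2=O
F0 | step 6 | none | none
F4 | step 2 | (E)-3-{2-[4-(benzyloxy)phenyl]ethenyl}-5-methoxyphenol | COc1cc(O)cc(/C=C/c2ccc(OCc3ccccc3)cc2)c1
F5 | step 3 | (4-vinylphenyl)boronic acid | C=Cc1ccc(B(O)O)cc1
A1 | alternative 1 | benzyl 2,4-dihydroxy-6-{2-[4-(3-{2-[4-(benzyloxy)phenyl]ethyl}-5-methoxyphenoxy)phenyl]ethyl}benzoate | O=C(OCc1ccccc1)c1c(O)cc(O)cc1CCc1ccc(Oc2cc(OC)cc(CCc3ccc(OCc4ccccc4)cc3)c2)cc1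
A2 | alternative 1 | 6-{6-[4-(3-{2-[4-(benzyloxy)phenyl]ethyl}-5-methoxyphenoxy)phenyl]-2,4-dioxohexyl}-2,2-dimethyl-4H-1,3-dioxin-4-one | CC1(C)OC(CC(=O)CC(=O)CCc2ccc(Oc3cc(OC)cc(CCc4ccc(OCc5ccccc5)cc4)c3)cc2)=CC(=O)O1
A3 | alternative 2 | 5-{2-[4-(benzyloxy)phenyl]ethyl}cyclohexane-1,3-dione | O=C1CC(=O)CC(CCc2ccc(OCc3ccccc3)cc2)C1
A4 | alternative 2 | (E)-6-[4-(benzyloxy)phenyl]hex-3-en-2-one | CC(=O)/C=C/CCc1ccc(OCc2ccccc2)cc1
A5 | alternative 2 | dimethyl malonate | COC(=O)CC(=O)OC
A6 | alternative 3 | benzyl 2-hydroxy-4-methoxy-6-{2-[4-(3-{2-[4-(benzyloxy)phenyl]ethyl}-5-methoxyphenoxy)phenyl]ethyl}benzoate | O=C(OCc1ccccc1)c1c(O)cc(OC)cc1CCc1ccc(Oc2cc(OC)cc(CCc3ccc(OCc4ccccc4)cc3)c2)cc1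
A7 | alternative 3 | benzyl 5-[4-(3-{2-[4-(benzyloxy)phenyl]ethyl}-5-methoxyphenoxy)phenyl]pent-2-ynoate | O=C(OCc1ccccc1)C#CCCc1ccc(Oc2cc(OC)cc(CCc3ccc(OCc4ccccc4)cc3)c2)cc1
A8 | alternative 3 | (Z)-1,3-dimethoxy-1-(trimethylsilyloxy)buta-1,3-diene | C=C(OC)/C=C(/OC)O[Si](C)(C)C
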